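The product is the complex with three exchanged, and the starting complex destroys it by the last step of the scheme, so a bigger charge may not mean more product in the flask.

    starting complex + incoming ligand ⇌ leaving ligand + complex with one exchanged (K1 = 0.629, k1 = 0.589 M⁻¹ h⁻¹)
    complex with one exchanged + incoming ligand ⇌ leaving ligand + complex with two exchanged (K2 = 35, k2 = 1.05 M⁻¹ h⁻¹)
    complex with two exchanged + incoming ligand ⇌ leaving ligand + complex with three exchanged (K3 = 13, k3 = 1.49 M⁻¹ h⁻¹)
    starting complex + complex with three exchanged → side product (k4 = 1.76 M⁻¹ h⁻¹)

| flask | starting complex | incoming ligand | time |
|---|---|---|---|
| elm | 30 mM | 43.5 mM | 2.5 d |
| birch | 60 mM | 43.5 mM | 2.5 d |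
| cedar | 120 mM | 43.5 mM | 2.5 d |
| oak | 250 mM | 43.5 mM | 2.5 d |
| larch | 500 mM | 43.5 mM | 2.5 d |

- share of complex with three exchanged in all that became complex with three exchanged or side product for elm, birch, cedar, oak, larch, in this order
- how that number moves from the first to the last of them (rises, then falls / falls all the way / falls, then rises / hardly changes / rises all the way)

- percentages count the starting complex that a species holds: one side product counts as two
- "hardly changes" means that all values lie within two and a half points (for a concentration: within two and a half percent of the largest)
- run time (elm): 2.5 d

At a given moment, the starting complex acts on each complex with three exchanged as a pseudo-first-order scavenger. In elm, that step's half-life at the charged amounts is 0.55 d, shorter than the run of 2.5 d. So I expect the product to stand at its making rate times its scavenging lifetime, while the rest of what is made passes into side product, which counts double.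

I therefore carry one number, the scavenging count: rate constant of the last step times charged starting complex times run time, which in elm is 3.17, the run measured in scavenging lifetimes. If the making rate holds steady, it cancels, and the share is 1/(2N − 1), with N the count. The ligand steps drop out of this reckoning:

- elm, 30 mM: count 3.17, share 18.7%
- birch, 60 mM: count 6.34, share 8.57%
- cedar, 120 mM: count 12.7, share 4.11%
- oak, 250 mM: count 26.4, share 1.93%
- larch, 500 mM: count 52.8, share 0.956%

Reading down, the count climbs with the charge, so the share falls at every row , and the shape comes out as: falls all the way.

Reading the bottom row, each unit of incoming ligand spent removes at most one unit of starting complex. Larch can therefore lose at most 8.70% of its charge, and its count stands. Reading the top row, the ligand charge in elm exceeds the starting charge, so the starting complex can fall far. The true count then lies below the table's, and I hold 18.7% as low. That correction raises the first row, so I commit to a steady fall.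

The forecast gives 39%, 13%, 5%, 2.5% and 1%, with the shape falls all the way, on the ground that “triple-exchanged complex is scavenged ever faster and sits at a shrinking steady level”. For elm it stands above my figure.

The flask gives 35.9%, 13.8%, 4.85%, 2.17% and 1.16%, and the shape is: falls all the way. At 1.25 d, elm holds 59.1% of its starting complex and birch holds 67.9%. With these amounts in place of the charges, elm's scavenging count becomes 1.87, for a share of 36.4%. Birch's count becomes 4.30, for a share of 13.1% beside the flask's 13.8%.

The numbers are invented, and the outcome is calculated.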